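## Analysis of the target

Gnetucleistol F (22) is a trans-2-aryl-3-hydroxymethyl-2,3-dihydrobenzofuran. Ring A is the benzo ring (benzofuran numbering, C3a to C7a) with a methoxy group on C7 and an (E)-3,5-dihydroxystyryl group on C5; ring B is the dihydrofuran (O1, C2, C3); ring C is the 4-hydroxy-3,5-dimethoxyphenyl group on C2; ring D is the resorcinol ring of the stilbene. There are two stereocentres, C2 (R) and C3 (S). They are neighbours, both are benzylic, and the aryl group on C2 and the hydroxymethyl group on C3 are trans, which is also the more stable arrangement. The sensitive parts are the three free phenols, the electron-rich stilbene (acid, light, oxidants) and the C2–O1 bond, a para-hydroxybenzyl aryl ether that can ionise under acid. The connectivity is easy to assemble; the difficulty is the absolute configuration of two contiguous benzylic centres in a framework without a directing group, whose assembly by phenol coupling would be racemic. The strategy rests on two features. First, C3 bears a one-carbon substituent and C2 bears oxygen, so C3–C2–O1 can be read as the α-carbon, β-carbon and oxygen of an aldol between an arylacetic acid derivative (ring A) and an aromatic aldehyde (ring C). Second, C7a, the carbon of ring A bound to O1, is para to C5, and C5 carries a carbon substituent; if that carbon is an ester, a fluorine on C7a is activated for displacement by the aldol oxygen, and the same ester later becomes the aldehyde for the stilbene.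

## Retrosynthetic reasoning

**22 to 21.** The last operation is the cleavage of three aryl O–CH2 bonds. All three phenols are carried as methoxymethyl ethers (21) so that one mild acid treatment frees them together. The primary alcohol needs no protection at any stage.

**21 to 16 and 20.** The stilbene is cut at its C=C bond. The aldehyde is placed on ring A (16) and the phosphonate on ring D (20), because the core synthesis delivers a C5 carboxyl carbon that is easily brought to the aldehyde level, and because a benzylic phosphonate gives the E olefin reliably. Phosphonate 20 is achiral and comes in three steps from 17 through 18 and 19. The olefination must tolerate the free hydroxymethyl group of 16.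

**16 to 15 to 14.** These are changes of oxidation level only. The C5 formyl group and the C3 hydroxymethyl group both derive from carboxyl-level carbons in 14, namely the ring A methyl ester and the acyl oxazolidinone. One hydride reduction gives diol 15 and releases the auxiliary, and a selective benzylic oxidation gives 16. What is gained is that 14 carries exactly the two groups the key step needs: the ester that activates C7a and the imide that carries the chirality.

**14 to 8 and 10 (key disconnection).** Ring B is cut at C2–C3 and at O1–C7a. C2–C3 is chosen because both stereocentres lie on it and cutting it exposes an aldol between imide 8 and aldehyde 10. O1–C7a is chosen over O1–C2 because the C2–O bond is then made in the aldol with defined configuration, and the later aryl ether formation touches no stereocentre. In the forward direction the Z-boron enolate 11 adds to 10 to give aldolate 12. Freeing the hydroxyl group gives 13, and its alkoxide displaces the fluorine on C7a.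

**8 to 5 and 6; 5 to 4 to 2 and 3; 2 to 1.** The imide N–C bond is formed from acid 5 and auxiliary 6 through mixed anhydride 7. The aryl–CH2 bond of 5 comes from a palladium-catalysed coupling of boronate 2 with bromoacetate 3, with the tert-butyl ester 4 cleaved by acid in the presence of the methyl ester. The C–B bond of 2 comes from C–H borylation of 1. This order is chosen because the 1,2,3,5-pattern of ring A cannot be reached by electrophilic substitution of 1 (which would go para to the methoxy group), whereas the C–H bond ortho to fluorine is the one favoured in iridium-catalysed borylation.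

**10 to 9.** The phenol of 9 is masked as a methoxymethyl ether. That group is inert to the boron reagent, to strong base, to the fluoride released in the key step and to hydride, which a silyl ether would not be.

## Alternatives that were turned down

**Alternative 1:** Ring B is cut at C2–C3 and O1–C2, so that C2 arrives as a benzylic sulfur ylide carbon and C3 and O1 sit on an ortho-quinone methide of ring A ([4+1]).
- Forward key step: a carbonate base would release both partners, the ylide carbon would add to the methide carbon, and the phenoxide would displace the sulfide, giving A1, (2R,3S)-5-bromo-3-(tert-butyldimethylsilyloxymethyl)-2-(3,5-dimethoxy-4-triisopropylsilyloxyphenyl)-7-methoxy-2,3-dihydrobenzofuran.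
- For it: the annulation is convergent, trans-selective by its mechanism, and the bromide on C5 would allow the styryl group to be attached by a single cross-coupling.
- Against it: the quinone methide needed here carries a silyloxymethyl group on the methide carbon, so it has a hydrogen that lets it tautomerise to an ortho-vinylphenol before the ylide arrives. The absolute configuration must come entirely from a stoichiometric chiral sulfide on a very electron-rich, easily ionised benzylic sulfonium salt. If control falls short, the by-product is the enantiomer of A1, which cannot be removed by ordinary purification.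
- Comparison: this alternative is stronger on step economy in the end game. The chosen route offers a covalently bound auxiliary with a well-understood transition state, and any stereochemical leakage appears as a separable diastereomer.

**Alternative 2:** The disconnection lies in ring D, not in the core: the resorcinol ring is unravelled to a triketone chain.
- Forward key step: the dianion of acetylacetone A4 would be acylated at its terminal carbon by the N-methoxy-N-methyl cinnamamide A3 of the protected core. Aqueous hydroxide in the same flask would close the terminal methyl carbon onto the cinnamoyl carbonyl and dehydrate, giving A2, gnetucleistol F bis(methoxymethyl) ether.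
- For it: two C–C bonds and an aromatic ring form in one flask, ring D never needs protecting groups, and the strongly basic step meets no epimerisable centre.
- Against it: the key step is spent on an achiral ring that can be bought ready-made (as in 17), while the real problem, C2 and C3, is left to some other method. The unsaturated triketone has competing modes of reaction (conjugate addition of the dianion, closure through oxygen to a pyranone). A3 needs extra steps from an aldehyde such as 16.
- Comparison: it is stronger only in avoiding phenol protection on ring D. The chosen route reaches the stilbene from 16 in one olefination and puts its risk where the stereochemistry is decided.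

**Alternative 3:** Ring B is cut at the aryl–C2 bond and at O1–C2. C3 is the single stereocentre of a desymmetrised 2-arylpropane-1,3-diol oxidised to an aldehyde at one arm, and ring C arrives as an arylmagnesium bromide.
- Forward key step: addition to the aldehyde, then a quench with methanolic acid that removes the acetal and silyl groups, ionises the new benzylic alcohol, and lets the C7a phenol close ring B, giving A5, (2R,3S)-5-bromo-2-(4-hydroxy-3,5-dimethoxyphenyl)-3-(hydroxymethyl)-7-methoxy-2,3-dihydrobenzofuran.
- For it: C2 needs no control in the addition, because the cationic closure is governed by product stability and gives the trans ring. The product is already deprotected and carries a bromide for the styryl group.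
- Against it: all the chirality rests on C3 at a stage where it is the α-carbon of an α-aryl aldehyde. That centre is easily enolised by the basic organomagnesium reagent, so racemisation and enolisation in place of addition are built-in risks. Desymmetrising the diol and differentiating its two arms cost steps. The benzylic cation can also be trapped by methanol.
- Comparison: its ring closure is more robust than the SNAr closure chosen here, since nothing can fragment. The chosen route offers both stereocentres set together in one reagent-controlled C–C bond formation, chirality that never rests on an enolisable aldehyde, and an auxiliary still attached when the ring is closed.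

Key step: step 6

Assumption: after methanolysis of the boron aldolate, the boron by-product Bu2BOMe and the methanol are removed with the volatiles, so that neither a borate nor methoxide interferes when the base is added.

## Route

Step 1
Reactants: 1 methyl 4-fluoro-3-methoxybenzoate
Product: 2 methyl 4-fluoro-3-methoxy-5-(4,4,5,5-tetramethyl-1,3,2-dioxaborolan-2-yl)benzoate
Conditions: [Ir(OMe)(cod)]2 (1.5 mol%), 4,4′-di-tert-butyl-2,2′-bipyridine (3 mol%), B2pin2 (1.0 equiv), THF, 65 °C
Reagents that add atoms: bis(pinacolato)diboron, CC1(C)OB(OC1(C)C)B1OC(C)(C)C(C)(C)O1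
Why: Iridium-catalysed aromatic C–H borylation is governed by steric access and C–H acidity; C5–H has only the small, acidifying fluorine as ortho neighbour, whereas C6–H is ortho to the ester and C2–H lies between two substituents, so boron should enter ortho to fluorine.

Step 2
Reactants: 2 methyl 4-fluoro-3-methoxy-5-(4,4,5,5-tetramethyl-1,3,2-dioxaborolan-2-yl)benzoate; 3 tert-butyl bromoacetate (1.5 equiv)
Product: 4 methyl 3-(2-tert-butoxy-2-oxoethyl)-4-fluoro-5-methoxybenzoate
Conditions: Pd(OAc)2 (3 mol%), P(o-tol)3 (9 mol%), K3PO4, THF/H2O, rt → 40 °C
Reagents that add atoms: none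
Why: Suzuki–Miyaura-type sp2–sp3 coupling of an arylboronate with an α-bromo ester: oxidative addition of the activated C–Br bond to zerovalent palladium, transmetalation of the aryl group and reductive elimination. The tert-butyl ester resists the phosphate base and is orthogonal to the methyl ester.

Step 3
Reactants: 4 methyl 3-(2-tert-butoxy-2-oxoethyl)-4-fluoro-5-methoxybenzoate
Product: 5 2-(2-fluoro-3-methoxy-5-methoxycarbonylphenyl)acetic acid
Conditions: CF3CO2H/CH2Cl2 (1:3), rt
Reagents that add atoms: none
Why: Acidolysis of the tert-butyl ester through the tert-butyl cation, which leaves as 2-methylpropene; the methyl ester, the aryl fluoride and the methyl ether are inert.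

Step 4
Reactants: 5 2-(2-fluoro-3-methoxy-5-methoxycarbonylphenyl)acetic acid; 6 (R)-4-benzyl-2-oxazolidinone
Product: 8 (R)-4-benzyl-3-[2-(2-fluoro-3-methoxy-5-methoxycarbonylphenyl)acetyl]oxazolidin-2-one, via mixed pivalic anhydride 7 (not isolated)
Conditions: t-BuCOCl, NEt3, THF, −20 °C; then 6, LiCl, −20 °C → rt
Reagents that add atoms: none
Why: Mixed-anhydride N-acylation of the oxazolidinone; the hindered pivaloyl carbonyl of 7 is not attacked, so the arylacetyl group is transferred, and LiCl with NEt3 makes the oxazolidinone nucleophilic enough without a strong base that could touch the fluoroarene or the ester.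

Step 5
Reactants: 9 syringaldehyde (4-hydroxy-3,5-dimethoxybenzaldehyde)
Product: 10 3,5-dimethoxy-4-(methoxymethoxy)benzaldehyde
Conditions: MOMCl, i-Pr2NEt, CH2Cl2, 0 °C → rt
Reagents that add atoms: chloromethyl methyl ether, COCCl
Why: O-alkylation of the acidic phenol (Williamson-type, through the oxocarbenium-like chloromethyl ether); the resulting acetal is inert to the boron reagent, strong base, fluoride and hydride used later.

Step 6
Reactants: 8 (R)-4-benzyl-3-[2-(2-fluoro-3-methoxy-5-methoxycarbonylphenyl)acetyl]oxazolidin-2-one; 10 3,5-dimethoxy-4-(methoxymethoxy)benzaldehyde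
Product: 14 methyl (2R,3R)-3-[(R)-4-benzyl-2-oxooxazolidine-3-carbonyl]-2-[3,5-dimethoxy-4-(methoxymethoxy)phenyl]-7-methoxy-2,3-dihydrobenzofuran-5-carboxylate, via Z-boron enolate 11 (not isolated), via boron aldolate 12 (not isolated), via syn-aldol 13 (not isolated)
Conditions: Bu2BOTf (1.1 equiv), i-Pr2NEt (1.3 equiv), CH2Cl2, −78 → 0 °C; 10, −78 → 0 °C; MeOH, 0 °C, then evaporation (MeOH, then toluene); KN(SiMe3)2 (2.2 equiv, of which 1.1 equiv neutralises the ammonium triflate), DMF, −40 → −20 °C; AcOH
Reagents that add atoms: none
Why: Proposed new method: Bu2BOTf and i-Pr2NEt convert 8 into the Z-boron enolate 11, which adds to 10 through a closed six-membered chair transition state (aldehyde aryl group equatorial, oxazolidinone carbonyl turned away from the enolate oxygen, attack on the enolate face remote from the benzyl group) to give the syn aldolate 12. Methanolysis frees the hydroxyl group of 13 and the boron leaves as volatile Bu2BOMe; KN(SiMe3)2 then forms the potassium alkoxide, which adds to C7a in a 5-exo-trig manner to give an anionic σ-adduct whose charge is taken up by the para ester, and loss of fluoride restores ring A and closes ring B. The closest known reaction types are the Evans syn aldol of arylacetyl oxazolidinones with aromatic aldehydes and the intramolecular SNAr etherification of 2-(2-fluoroaryl)ethanol alkoxides to dihydrobenzofurans, together with tandem addition–SNAr annulations; what is new is the use of an imide aldolate as the SNAr nucleophile without isolation. C3 (the enolate carbon) and C2 (the aldehyde carbon) are both set in the aldol by the (R)-benzyl group of the auxiliary, and no bond to either centre is touched in the ring closure, so the (2R,3R) syn aldol becomes the trans ring with the C2 and C3 configuration of the target. The step needs absolute and syn selectivity in the aldol and, in the second stage, attack of the alkoxide on C7a in preference to retro-aldol cleavage or attack on the oxazolidinone carbonyl; the first is secured by the Z enolate and the auxiliary, the second by the position of fluorine (ortho to the side chain, para to the ester), the five-membered ring size and the low temperature, which disfavours fragmentation. A C3 enolate of 14 cannot easily expel O1, because the C2–O1 bond lies in the ring plane and is orthogonal to the enolate π system, and C3 is in any case most stable trans. Any leakage of configuration would show up as a diastereomer of 14, since the auxiliary is still attached, and could be removed at this stage.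

Step 7
Reactants: 14 methyl (2R,3R)-3-[(R)-4-benzyl-2-oxooxazolidine-3-carbonyl]-2-[3,5-dimethoxy-4-(methoxymethoxy)phenyl]-7-methoxy-2,3-dihydrobenzofuran-5-carboxylate
Product: 15 [(2R,3S)-2-[3,5-dimethoxy-4-(methoxymethoxy)phenyl]-5-(hydroxymethyl)-7-methoxy-2,3-dihydrobenzofuran-3-yl]methanol
Conditions: LiAlH4 (2.5 equiv), THF, −10 → 0 °C; aqueous potassium sodium tartrate
Reagents that add atoms: none
Why: Hydride reduction: the exocyclic imide carbonyl is the more electrophilic one and is reduced to the hydroxymethyl group with release of the intact auxiliary, and the ring A ester is reduced to the benzylic alcohol. Neither stereocentre is involved; the C3 descriptor changes from R to S only because the substituent priorities change.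

Step 8
Reactants: 15 [(2R,3S)-2-[3,5-dimethoxy-4-(methoxymethoxy)phenyl]-5-(hydroxymethyl)-7-methoxy-2,3-dihydrobenzofuran-3-yl]methanol
Product: 16 (2R,3S)-2-[3,5-dimethoxy-4-(methoxymethoxy)phenyl]-3-(hydroxymethyl)-7-methoxy-2,3-dihydrobenzofuran-5-carbaldehyde
Conditions: activated MnO2 (15 equiv), CH2Cl2, rt
Reagents that add atoms: none
Why: Chemoselective benzylic oxidation on the MnO2 surface: the C5 hydroxymethyl group is benzylic and on an electron-rich ring and is oxidised, whereas the C3 hydroxymethyl group is an ordinary primary alcohol and should be left.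

Step 9
Reactants: 17 3,5-dihydroxybenzyl alcohol
Product: 18 3,5-bis(methoxymethoxy)benzyl alcohol
Conditions: MOMCl (2.2 equiv), K2CO3, acetone, 0 °C → rt
Reagents that add atoms: chloromethyl methyl ether, COCCl
Why: Phenol-selective O-alkylation: carbonate deprotonates only the phenols, so the two phenoxides are alkylated and the benzylic alcohol stays free.

Step 10
Reactants: 18 3,5-bis(methoxymethoxy)benzyl alcohol
Product: 19 3,5-bis(methoxymethoxy)benzyl bromide
Conditions: CBr4, PPh3, CH2Cl2, 0 °C
Reagents that add atoms: carbon tetrabromide, BrC(Br)(Br)Br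
Why: Appel reaction; the alkoxyphosphonium intermediate is displaced by bromide under neutral conditions, so the acid-labile acetals survive.

Step 11
Reactants: 19 3,5-bis(methoxymethoxy)benzyl bromide
Product: 20 diethyl 3,5-bis(methoxymethoxy)benzylphosphonate
Conditions: P(OEt)3 (neat), 120 °C
Reagents that add atoms: triethyl phosphite, CCOP(OCC)OCC
Why: Michaelis–Arbuzov reaction: SN2 attack of phosphorus on the benzylic bromide and dealkylation of the phosphonium salt by bromide, which leaves as volatile bromoethane.

Step 12
Reactants: 16 (2R,3S)-2-[3,5-dimethoxy-4-(methoxymethoxy)phenyl]-3-(hydroxymethyl)-7-methoxy-2,3-dihydrobenzofuran-5-carbaldehyde; 20 diethyl 3,5-bis(methoxymethoxy)benzylphosphonate (2.0 equiv)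
Product: 21 [(2R,3S)-5-[(E)-2-[3,5-bis(methoxymethoxy)phenyl]vinyl]-2-[3,5-dimethoxy-4-(methoxymethoxy)phenyl]-7-methoxy-2,3-dihydrobenzofuran-3-yl]methanol
Conditions: KOt-Bu (3.0 equiv), THF, 0 °C → rt
Reagents that add atoms: none
Why: Horner–Wadsworth–Emmons olefination: reversible addition of the benzylic phosphonate anion to the aldehyde and elimination through the less crowded oxaphosphetane give the E-stilbene. The free hydroxymethyl group only consumes one equivalent of base, and C3 is no longer acidic.

Step 13
Reactants: 21 [(2R,3S)-5-[(E)-2-[3,5-bis(methoxymethoxy)phenyl]vinyl]-2-[3,5-dimethoxy-4-(methoxymethoxy)phenyl]-7-methoxy-2,3-dihydrobenzofuran-3-yl]methanol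
Product: 22 gnetucleistol F, 5-[(E)-2-[(2R,3S)-2-(4-hydroxy-3,5-dimethoxyphenyl)-3-(hydroxymethyl)-7-methoxy-2,3-dihydrobenzofuran-5-yl]vinyl]benzene-1,3-diol
Conditions: HCl (conc., 10 equiv), MeOH, 40 °C, dark
Reagents that add atoms: none
Why: Acid-catalysed acetal cleavage: each protonated methoxymethyl ether loses the phenol and the oxocarbenium ion is trapped by methanol as dimethoxymethane. Dilute acid and moderate temperature are chosen so that neither the C2–O1 bond nor the stilbene is protonated productively.

## Compound list

1 | methyl 4-fluoro-3-methoxybenzoate | COC(=O)c1ccc(F)c(OC)c1 | starting material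
2 | methyl 4-fluoro-3-methoxy-5-(4,4,5,5-tetramethyl-1,3,2-dioxaborolan-2-yl)benzoate | COC(=O)c1cc(B2OC(C)(C)C(C)(C)O2)c(F)c(OC)c1 | intermediate
3 | tert-butyl bromoacetate | CC(C)(C)OC(=O)CBr | starting material
4 | methyl 3-(2-tert-butoxy-2-oxoethyl)-4-fluoro-5-methoxybenzoate | COC(=O)c1cc(CC(=O)OC(C)(C)C)c(F)c(OC)c1 | intermediate
5 | 2-(2-fluoro-3-methoxy-5-methoxycarbonylphenyl)acetic acid | COC(=O)c1cc(CC(=O)O)c(F)c(OC)c1 | intermediate
6 | (R)-4-benzyl-2-oxazolidinone | O=C1OC[C@@H](Cc2ccccc2)N1 | starting material
7 | 2-(2-fluoro-3-methoxy-5-methoxycarbonylphenyl)acetic pivalic anhydride | COC(=O)c1cc(CC(=O)OC(=O)C(C)(C)C)c(F)c(OC)c1 | intermediate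
8 | (R)-4-benzyl-3-[2-(2-fluoro-3-methoxy-5-methoxycarbonylphenyl)acetyl]oxazolidin-2-one | COC(=O)c1cc(CC(=O)N2[C@H](Cc3ccccc3)COC2=O)c(F)c(OC)c1 | intermediate
9 | syringaldehyde (4-hydroxy-3,5-dimethoxybenzaldehyde) | COc1cc(C=O)cc(OC)c1O | starting material
10 | 3,5-dimethoxy-4-(methoxymethoxy)benzaldehyde | COCOc1c(OC)cc(C=O)cc1OC | intermediate
11 | (R)-4-benzyl-3-[(Z)-1-(dibutylboryloxy)-2-(2-fluoro-3-methoxy-5-methoxycarbonylphenyl)vinyl]oxazolidin-2-one | CCCCB(CCCC)O/C(=C\c1cc(C(=O)OC)cc(OC)c1F)N1[C@H](Cc2ccccc2)COC1=O | intermediate
12 | (R)-4-benzyl-3-[(2R,3R)-3-(dibutylboryloxy)-3-[3,5-dimethoxy-4-(methoxymethoxy)phenyl]-2-(2-fluoro-3-methoxy-5-methoxycarbonylphenyl)propanoyl]oxazolidin-2-one | COCOc1c(OC)cc([C@H](OB(CCCC)CCCC)[C@@H](c2cc(C(=O)OC)cc(OC)c2F)C(=O)N2[C@H](Cc3ccccc3)COC2=O)cc1OC | intermediate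
13 | (R)-4-benzyl-3-[(2R,3R)-3-[3,5-dimethoxy-4-(methoxymethoxy)phenyl]-2-(2-fluoro-3-methoxy-5-methoxycarbonylphenyl)-3-hydroxypropanoyl]oxazolidin-2-one | COCOc1c(OC)cc([C@H](O)[C@@H](c2cc(C(=O)OC)cc(OC)c2F)C(=O)N2[C@H](Cc3ccccc3)COC2=O)cc1OC | intermediate
14 | methyl (2R,3R)-3-[(R)-4-benzyl-2-oxooxazolidine-3-carbonyl]-2-[3,5-dimethoxy-4-(methoxymethoxy)phenyl]-7-methoxy-2,3-dihydrobenzofuran-5-carboxylate (2,3-trans) | COCOc1c(OC)cc([C@@H]2Oc3c(OC)cc(C(=O)OC)cc3[C@H]2C(=O)N2[C@H](Cc3ccccc3)COC2=O)cc1OC | intermediate
15 | [(2R,3S)-2-[3,5-dimethoxy-4-(methoxymethoxy)phenyl]-5-(hydroxymethyl)-7-methoxy-2,3-dihydrobenzofuran-3-yl]methanol | COCOc1c(OC)cc([C@@H]2Oc3c(OC)cc(CO)cc3[C@H]2CO)cc1OC | intermediate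
16 | (2R,3S)-2-[3,5-dimethoxy-4-(methoxymethoxy)phenyl]-3-(hydroxymethyl)-7-methoxy-2,3-dihydrobenzofuran-5-carbaldehyde | COCOc1c(OC)cc([C@@H]2Oc3c(OC)cc(C=O)cc3[C@H]2CO)cc1OC | intermediate
17 | 3,5-dihydroxybenzyl alcohol | OCc1cc(O)cc(O)c1 | starting material
18 | 3,5-bis(methoxymethoxy)benzyl alcohol | COCOc1cc(CO)cc(OCOC)c1 | intermediate
19 | 3,5-bis(methoxymethoxy)benzyl bromide | COCOc1cc(CBr)cc(OCOC)c1 | intermediate
20 | diethyl 3,5-bis(methoxymethoxy)benzylphosphonate | CCOP(=O)(Cc1cc(OCOC)cc(OCOC)c1)OCC | intermediate
21 | [(2R,3S)-5-[(E)-2-[3,5-bis(methoxymethoxy)phenyl]vinyl]-2-[3,5-dimethoxy-4-(methoxymethoxy)phenyl]-7-methoxy-2,3-dihydrobenzofuran-3-yl]methanol | COCOc1c(OC)cc([C@@H]2Oc3c(OC)cc(/C=C/c4cc(OCOC)cc(OCOC)c4)cc3[C@H]2CO)cc1OC | intermediate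
22 | gnetucleistol F | COc1cc([C@@H]2Oc3c(OC)cc(/C=C/c4cc(O)cc(O)c4)cc3[C@H]2CO)cc(OC)c1O | target

## Step count and risk

Total step count: 13. Longest linear sequence: 9 (steps 1, 2, 3, 4, 6, 7, 8, 12, 13).

**Step 6 (key step, proposed new method).** The most likely failure is fragmentation of the potassium aldolate by retro-aldol cleavage before it reaches C7a, because the leaving enolate is stabilised by the imide and the aryl group. If the fragments recombine without boron, the configuration erodes. Transfer of the alkoxide to the oxazolidinone carbonyl, and masking of the alkoxide by boron that was not fully removed, are the other ways the closure can be lost.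

Fallback by known chemistry, setting out from 8 and 10 and returning at 15:
- The boron aldol is run alone with the usual oxidative work-up (pH 7 buffer, MeOH, H2O2) and 13 is isolated.
- LiBH4 (THF, 1 equiv MeOH, 0 °C) reduces the imide, which removes the auxiliary and with it the retro-aldol pathway while sparing the aryl methyl ester. This should give the diol methyl 3-[(1R,2S)-1-[3,5-dimethoxy-4-(methoxymethoxy)phenyl]-1,3-dihydroxypropan-2-yl]-4-fluoro-5-methoxybenzoate F1.
- Either hydroxyl group of this diol could close a five-membered ring onto C7a, so the primary one is blocked with Ph3CCl, NEt3 and DMAP in CH2Cl2 as the trityl ether methyl 3-[(1R,2S)-1-[3,5-dimethoxy-4-(methoxymethoxy)phenyl]-1-hydroxy-3-(trityloxy)propan-2-yl]-4-fluoro-5-methoxybenzoate F2. Trityl is chosen because it cannot migrate to the neighbouring alkoxide.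
- KN(SiMe3)2 in THF/DMF at 0 °C then performs the same SNAr etherification on a substrate that cannot fragment, giving methyl (2R,3S)-2-[3,5-dimethoxy-4-(methoxymethoxy)phenyl]-7-methoxy-3-(trityloxymethyl)-2,3-dihydrobenzofuran-5-carboxylate F3.
- LiAlH4 reduces the ester to [(2R,3S)-2-[3,5-dimethoxy-4-(methoxymethoxy)phenyl]-7-methoxy-3-(trityloxymethyl)-2,3-dihydrobenzofuran-5-yl]methanol F4.
- 80% aqueous AcOH at room temperature removes the trityl group without touching the aryl methoxymethyl ethers and returns to the route at 15.

**Step 2.** Protodeboronation of the ortho-fluoro arylboronate under aqueous base may outrun transmetalation, and the bromoacetate may be consumed by hydrolysis or reduction. Fallback, setting out from 2 and returning at 4: bromodeboronation with CuBr2 in MeOH/H2O at 80 °C gives methyl 3-bromo-4-fluoro-5-methoxybenzoate F5. This is coupled with the commercial Reformatsky reagent BrZnCH2CO2t-Bu (Pd2(dba)3, XPhos, THF, 50 °C) to give 4. The polarity is reversed (aryl electrophile, zinc enolate nucleophile) and no aqueous base is needed.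

**Step 7.** Hydride may attack the ring carbonyl of the oxazolidinone because the exocyclic carbonyl sits on the branched C3, which would open the auxiliary without releasing the alcohol. The basic aluminate may also enolise C3 before reduction. Fallback, setting out from 14 and returning at 15: LiOH/H2O2 (THF/H2O, 0 °C) cleaves the exocyclic carbonyl selectively through the hydroperoxide anion and spares the aryl methyl ester. This gives (2R,3R)-2-[3,5-dimethoxy-4-(methoxymethoxy)phenyl]-7-methoxy-5-methoxycarbonyl-2,3-dihydrobenzofuran-3-carboxylic acid F6, whose carboxylate is not enolisable. LiAlH4 (THF, 0 °C → rt) then reduces acid and ester together to 15.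

**Step 13.** Protonation of the electron-rich stilbene (para to O1) may lead to capture of the resulting benzylic cation by methanol or by a resorcinol ring of a second molecule, and acid may also ionise the C2–O1 bond. Fallback, setting out from 16 and returning at 22, in which acid is used before the stilbene exists and the last C–C bond is made with free phenols:
- 2 M aqueous HCl in THF at 40 °C removes the single methoxymethyl group from 16, whose ring A is deactivated by the formyl group, giving (2R,3S)-2-(4-hydroxy-3,5-dimethoxyphenyl)-3-(hydroxymethyl)-7-methoxy-2,3-dihydrobenzofuran-5-carbaldehyde F7.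
- Wittig methylenation (Ph3PCH3Br, KOt-Bu, 4 equiv each, THF, 0 °C → rt) gives 4-[(2R,3S)-5-ethenyl-3-(hydroxymethyl)-7-methoxy-2,3-dihydrobenzofuran-2-yl]-2,6-dimethoxyphenol F8.
- A Mizoroki–Heck reaction with commercial 5-iodobenzene-1,3-diol (Oc1cc(O)cc(I)c1; Pd(OAc)2, P(o-tol)3, NEt3, DMF, 90 °C) arylates the terminal carbon of the styrene and gives 22 directly as the E isomer.

## Further compounds

F1 | step 6 | methyl 3-[(1R,2S)-1-[3,5-dimethoxy-4-(methoxymethoxy)phenyl]-1,3-dihydroxypropan-2-yl]-4-fluoro-5-methoxybenzoate | COCOc1c(OC)cc([C@H](O)[C@@H](c2cc(C(=O)OC)cc(OC)c2F)CO)cc1OC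
F2 | step 6 | methyl 3-[(1R,2S)-1-[3,5-dimethoxy-4-(methoxymethoxy)phenyl]-1-hydroxy-3-(trityloxy)propan-2-yl]-4-fluoro-5-methoxybenzoate | COCOc1c(OC)cc([C@H](O)[C@@H](c2cc(C(=O)OC)cc(OC)c2F)COC(c2ccccc2)(c2ccccc2)c2ccccc2)cc1OC
F3 | step 6 | methyl (2R,3S)-2-[3,5-dimethoxy-4-(methoxymethoxy)phenyl]-7-methoxy-3-(trityloxymethyl)-2,3-dihydrobenzofuran-5-carboxylate | COCOc1c(OC)cc([C@@H]2Oc3c(OC)cc(C(=O)OC)cc3[C@H]2COC(c2ccccc2)(c2ccccc2)c2ccccc2)cc1OC
F4 | step 6 | [(2R,3S)-2-[3,5-dimethoxy-4-(methoxymethoxy)phenyl]-7-methoxy-3-(trityloxymethyl)-2,3-dihydrobenzofuran-5-yl]methanol | COCOc1c(OC)cc([C@@H]2Oc3c(OC)cc(CO)cc3[C@H]2COC(c2ccccc2)(c2ccccc2)c2ccccc2)cc1OC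
F5 | step 2 | methyl 3-bromo-4-fluoro-5-methoxybenzoate | COC(=O)c1cc(Br)c(F)c(OC)c1
F6 | step 7 | (2R,3R)-2-[3,5-dimethoxy-4-(methoxymethoxy)phenyl]-7-methoxy-5-methoxycarbonyl-2,3-dihydrobenzofuran-3-carboxylic acid | COCOc1c(OC)cc([C@@H]2Oc3c(OC)cc(C(=O)OC)cc3[C@H]2C(=O)O)cc1OC
F7 | step 13 | (2R,3S)-2-(4-hydroxy-3,5-dimethoxyphenyl)-3-(hydroxymethyl)-7-methoxy-2,3-dihydrobenzofuran-5-carbaldehyde | COc1cc([C@@H]2Oc3c(OC)cc(C=O)cc3[C@H]2CO)cc(OC)c1O
F8 | step 13 | 4-[(2R,3S)-5-ethenyl-3-(hydroxymethyl)-7-methoxy-2,3-dihydrobenzofuran-2-yl]-2,6-dimethoxyphenol | COc1cc([C@@H]2Oc3c(OC)cc(C=C)cc3[C@H]2CO)cc(OC)c1O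
A1 | alternative 1 | (2R,3S)-5-bromo-3-(tert-butyldimethylsilyloxymethyl)-2-(3,5-dimethoxy-4-triisopropylsilyloxyphenyl)-7-methoxy-2,3-dihydrobenzofuran | COc1cc([C@@H]2Oc3c(OC)cc(Br)cc3[C@H]2CO[Si](C)(C)C(C)(C)C)cc(OC)c1O[Si](C(C)C)(C(C)C)C(C)C
A2 | alternative 2 | gnetucleistol F bis(methoxymethyl) ether | COCOc1c(OC)cc([C@@H]2Oc3c(OC)cc(/C=C/c4cc(O)cc(O)c4)cc3[C@H]2COCOC)cc1OC
A3 | alternative 2 | (E)-3-[(2R,3S)-2-[3,5-dimethoxy-4-(methoxymethoxy)phenyl]-7-methoxy-3-(methoxymethoxymethyl)-2,3-dihydrobenzofuran-5-yl]-N-methoxy-N-methylprop-2-enamide | COCOc1c(OC)cc([C@@H]2Oc3c(OC)cc(/C=C/C(=O)N(C)OC)cc3[C@H]2COCOC)cc1OC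
A4 | alternative 2 | acetylacetone (pentane-2,4-dione) | CC(=O)CC(C)=O
A5 | alternative 3 | (2R,3S)-5-bromo-2-(4-hydroxy-3,5-dimethoxyphenyl)-3-(hydroxymethyl)-7-methoxy-2,3-dihydrobenzofuran | COc1cc([C@@H]2Oc3c(OC)cc(Br)cc3[C@H]2CO)cc(OC)c1O
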